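Both end groups contain the same 1,1,5-trimethyl-3-oxygenated cyclohexane ring, so everything rests on one Diels–Alder reaction. The silyl dienol ether of mesityl oxide (C1'–C4', carotenoid numbering) adds methyl but-2-ynoate (C5', C6', C7') and closes ring C1'–C6' of the furanoid half through C4'–C5' and C1'–C6'; it exploits the 1,3-relation of the C3' oxygen to the gem-dimethyl carbon C1' and to the methyl-bearing C5'. The precursors are two achiral, open-chain compounds. One Sharpless epoxidation then sets C5/C6; C3 and C8' are relayed from it. A single C15 tetraol gives both the triol phosphonium salt and, by ring closure, the furanoid one; two Wittig reactions with the C10 dialdehyde finish the polyene.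

Key step: step 2

Remark: carotenoid locants are used (ring C1–C6, chain C7–C15, primed for the furanoid half); phosphonate 11 and dialdehyde 21 are assumed to be purchasable; tetraol 15 is divided between steps 10 and 11.

Step 1
Reactants: 1 mesityl oxide (4-methylpent-3-en-2-one)
Product: 3 tert-butyldimethyl[(4-methylpenta-1,3-dien-2-yl)oxy]silane, via lithium dienolate 2 (not isolated)
Conditions: LiN(i-Pr)2, THF, −78 °C; then t-BuMe2SiCl, DMPU, −78 °C to rt
Reagents that add atoms: tert-butyldimethylsilyl chloride CC(C)(C)[Si](C)(C)Cl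
Why: Kinetic deprotonation of the enone at its methyl group by the hindered amide gives the cross-conjugated lithium dienolate, and O-silylation (kinetic enolate trapping) should give the 2-silyloxy diene; no stereocentre is formed.

Step 2
Reactants: 3 tert-butyldimethyl[(4-methylpenta-1,3-dien-2-yl)oxy]silane; 4 methyl but-2-ynoate
Product: 5 methyl 4-[(tert-butyldimethylsilyl)oxy]-2,6,6-trimethylcyclohexa-1,4-diene-1-carboxylate
Conditions: neat, BHT (cat.), sealed tube, 160 °C
Reagents that add atoms: none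
Why: A concerted but asynchronous thermal [4+2] cycloaddition joins the nucleophilic CH2 terminus of the 2-silyloxy diene (C4') to the β-carbon of the ynoate (C5') and the gem-dimethyl terminus (C1') to the ester-bearing carbon (C6'); the closest known reaction type is the Diels–Alder reaction of 2-silyloxy-1,3-dienes and of 4-methylpenta-1,3-diene with but-2-ynoyl dienophiles. The one ring formed, the six-membered carbocycle C1'–C6', closes suprafacially on both partners in the [4π+2π] mode. No stereocentre is created, and this is intended: the adduct is achiral and carries the tetrasubstituted C5'=C6' alkene and the C3' enol ether from which every stereocentre is installed later. The selectivity required is regiochemical, and two substituent effects act in the same sense: the 2-silyloxy group puts the largest HOMO coefficient on C4' (para rule) and the 4,4-dimethyl terminus prefers the carbon next to the acceptor (ortho rule). An alkyne dienophile is used so that the residual alkene lies exactly at C5'=C6', and the quaternary C1' excludes aromatisation of the 1,4-diene. The hindered terminus makes the reaction slow, which is why heat and a radical inhibitor are specified.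

Step 3
Reactants: 5 methyl 4-[(tert-butyldimethylsilyl)oxy]-2,6,6-trimethylcyclohexa-1,4-diene-1-carboxylate
Product: 6 {4-[(tert-butyldimethylsilyl)oxy]-2,6,6-trimethylcyclohexa-1,4-dien-1-yl}methanol
Conditions: i-Bu2AlH, CH2Cl2, −78 °C; aqueous KNaC4H4O6 work-up
Reagents that add atoms: none
Why: 1,2-Reduction of the conjugated ester by the aluminium hydride should give the primary allylic alcohol and leave the silyl enol ether and both alkenes untouched; no stereocentre is formed.

Step 4
Reactants: 6 {4-[(tert-butyldimethylsilyl)oxy]-2,6,6-trimethylcyclohexa-1,4-dien-1-yl}methanol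
Product: 7 [(1S,6S)-4-[(tert-butyldimethylsilyl)oxy]-2,2,6-trimethyl-7-oxabicyclo[4.1.0]hept-3-en-1-yl]methanol
Conditions: Ti(O-i-Pr)4 (cat.), L-(+)-diethyl tartrate (cat.), t-BuOOH, 4 Å molecular sieves, CH2Cl2, −20 °C
Reagents that add atoms: tert-butyl hydroperoxide CC(C)(C)OO
Why: Sharpless asymmetric epoxidation: the titanium tartrate complex binds the C7 hydroxyl and delivers oxygen to one enantiotopic face of the tetrasubstituted C5=C6 alkene, so that C5 and C6 are set together by reagent control (1S,6S), while the unbound silyl enol ether should be left untouched at −20 °C.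

Step 5
Reactants: 7 [(1S,6S)-4-[(tert-butyldimethylsilyl)oxy]-2,2,6-trimethyl-7-oxabicyclo[4.1.0]hept-3-en-1-yl]methanol
Product: 9 (3R,4S)-3,4-dihydroxy-4-(hydroxymethyl)-3,5,5-trimethylcyclohexan-1-one, via epoxy ketone 8 (not isolated)
Conditions: HClO4 (cat.), THF–H2O, 0 °C
Reagents that add atoms: water O
Why: Acid-catalysed hydrolysis: the silyl enol ether is cleaved to ketone 8 first, and the protonated epoxide is then opened by water at C5, the tertiary carbon remote from the neopentyl, hydroxymethyl-bearing C6, with inversion at C5 and retention at C6, which should give the trans-5,6-diol with C5 (R).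

Step 6
Reactants: 9 (3R,4S)-3,4-dihydroxy-4-(hydroxymethyl)-3,5,5-trimethylcyclohexan-1-one
Product: 10 (1R,2R)-1,2-dihydroxy-2,6,6-trimethyl-4-oxocyclohexane-1-carbaldehyde
Conditions: SO3·pyridine, DMSO, i-Pr2NEt, CH2Cl2, 0 °C; used without delay
Reagents that add atoms: none
Why: Parikh–Doering oxidation (activated DMSO) converts the only oxidisable hydroxyl, the primary one at C7, into the aldehyde under cold, non-acidic conditions that should spare the β-hydroxy ketone, and C6 carries no hydrogen, so nothing can epimerise.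

Step 7
Reactants: 10 (1R,2R)-1,2-dihydroxy-2,6,6-trimethyl-4-oxocyclohexane-1-carbaldehyde; 11 ethyl (2E)-4-(diethoxyphosphoryl)-3-methylbut-2-enoate
Product: 13 ethyl (2E,4E)-5-[(1R,2R)-1,2-dihydroxy-2,6,6-trimethyl-4-oxocyclohexyl]-3-methylpenta-2,4-dienoate, via lithiated phosphonate 12 (not isolated)
Conditions: 11, LiN(SiMe3)2, THF, −78 °C; then 10, −78 to 0 °C
Reagents that add atoms: none
Why: Horner–Wadsworth–Emmons olefination: the α-carbon of the lithiated vinylogous phosphonate adds to the aldehyde far faster than to the ketone, and elimination of phosphate should give the (7E) alkene with the (9E) enoate in place, the anion being too weak a base to enolise the β-hydroxy ketone; no stereocentre is formed, and any (9Z) isomer is removed by chromatography.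

Step 8
Reactants: 13 ethyl (2E,4E)-5-[(1R,2R)-1,2-dihydroxy-2,6,6-trimethyl-4-oxocyclohexyl]-3-methylpenta-2,4-dienoate
Product: 14 ethyl (2E,4E)-3-methyl-5-[(1R,2R,4S)-1,2,4-trihydroxy-2,6,6-trimethylcyclohexyl]penta-2,4-dienoate
Conditions: Me4NBH(OAc)3, MeCN–AcOH, −25 °C
Reagents that add atoms: none
Why: Evans–Saksena hydroxyl-directed reduction: the axial tertiary 5-OH binds the triacetoxyborohydride and delivers hydride to its own face of the C3 ketone through a six-membered chair transition state, which should set C3 (S) anti to the 5-OH, while the dienoate is not reduced.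

Step 9
Reactants: 14 ethyl (2E,4E)-3-methyl-5-[(1R,2R,4S)-1,2,4-trihydroxy-2,6,6-trimethylcyclohexyl]penta-2,4-dienoate
Product: 15 (1R,2R,4S)-1-[(1E,3E)-5-hydroxy-3-methylpenta-1,3-dien-1-yl]-2,6,6-trimethylcyclohexane-1,2,4-triol
Conditions: i-Bu2AlH (excess), THF, −78 to −20 °C; aqueous KNaC4H4O6 work-up
Reagents that add atoms: none
Why: 1,2-Reduction of the dienoate ester with excess aluminium hydride (the three hydroxyls consume hydride) should give the primary allylic alcohol, and the neutral tartrate work-up spares the tertiary allylic alcohol; no stereocentre is touched.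

Step 10
Reactants: 15 (1R,2R,4S)-1-[(1E,3E)-5-hydroxy-3-methylpenta-1,3-dien-1-yl]-2,6,6-trimethylcyclohexane-1,2,4-triol
Product: 17 [(2E,4E)-3-methyl-5-[(1R,2R,4S)-1,2,4-trihydroxy-2,6,6-trimethylcyclohexyl]penta-2,4-dien-1-yl]triphenylphosphonium bromide, via allylic bromide 16 (not isolated)
Conditions: NBS, Me2S, CH2Cl2, −20 °C; then PPh3, rt
Reagents that add atoms: N-bromosuccinimide O=C1CCC(=O)N1Br; triphenylphosphine c1ccc(cc1)P(c1ccccc1)c1ccccc1
Why: Corey–Kim halogenation: the bromosulfonium reagent formed from NBS and Me2S should convert only the primary allylic hydroxyl into bromide 16 under non-acidic conditions (the saturated secondary and the hindered tertiary hydroxyls do not react), and SN2 alkylation of PPh3 by this bromide gives the phosphonium salt.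

Step 11
Reactants: 15 (1R,2R,4S)-1-[(1E,3E)-5-hydroxy-3-methylpenta-1,3-dien-1-yl]-2,6,6-trimethylcyclohexane-1,2,4-triol
Product: 18 (2R,6S,7aR)-2-[(2E)-4-hydroxybut-2-en-2-yl]-4,4,7a-trimethyl-2,4,5,6,7,7a-hexahydro-1-benzofuran-6-ol
Conditions: camphorsulfonic acid (cat.), CH2Cl2–THF, −20 °C; Et3N quench at full conversion
Reagents that add atoms: none
Why: Acid-catalysed SN1'-type cyclodehydration (furanoid oxide ring closure): ionisation of the tertiary, diene-conjugated C6–OH gives an allyl cation whose C8 terminus is captured by the 5-OH, which is held by C5 on one face of the planar cation only, so that with the (7E) geometry retained C9 should end trans to the C5 methyl group, that is (8R), kinetic control (weak acid, low temperature, early quench) being used to avoid re-ionisation of the bis-allylic ether.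

Step 12
Reactants: 18 (2R,6S,7aR)-2-[(2E)-4-hydroxybut-2-en-2-yl]-4,4,7a-trimethyl-2,4,5,6,7,7a-hexahydro-1-benzofuran-6-ol
Product: 20 [(2E)-3-[(2R,6S,7aR)-6-hydroxy-4,4,7a-trimethyl-2,4,5,6,7,7a-hexahydro-1-benzofuran-2-yl]but-2-en-1-yl]triphenylphosphonium bromide, via allylic bromide 19 (not isolated)
Conditions: NBS, Me2S, CH2Cl2, −20 °C; then PPh3, rt
Reagents that add atoms: N-bromosuccinimide O=C1CCC(=O)N1Br; triphenylphosphine c1ccc(cc1)P(c1ccccc1)c1ccccc1
Why: Corey–Kim halogenation of the primary allylic hydroxyl followed by SN2 alkylation of PPh3, both under non-acidic conditions, so that the allylic ether stereocentre C8' should not ionise and the secondary hydroxyl stays free.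

Step 13
Reactants: 20 [(2E)-3-[(2R,6S,7aR)-6-hydroxy-4,4,7a-trimethyl-2,4,5,6,7,7a-hexahydro-1-benzofuran-2-yl]but-2-en-1-yl]triphenylphosphonium bromide; 21 (2E,4E,6E)-2,7-dimethylocta-2,4,6-trienedial
Product: 23 (2E,4E,6E,8E,10E)-11-[(2R,6S,7aR)-6-hydroxy-4,4,7a-trimethyl-2,4,5,6,7,7a-hexahydro-1-benzofuran-2-yl]-2,7-dimethyldodeca-2,4,6,8,10-pentaenal, via phosphonium ylide 22 (not isolated)
Conditions: NaOMe, MeOH–CH2Cl2, 0 °C to rt, 21 in excess; then heptane, 80 °C
Reagents that add atoms: none
Why: Wittig olefination: the semi-stabilised allylic ylide 22, generated by methoxide in the presence of an excess of the symmetrical dialdehyde, should condense with one aldehyde group only to form C11'=C12', the free hydroxyl is tolerated, and heating equilibrates the (Z) isomer of the new bond to (E).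

Step 14
Reactants: 17 [(2E,4E)-3-methyl-5-[(1R,2R,4S)-1,2,4-trihydroxy-2,6,6-trimethylcyclohexyl]penta-2,4-dien-1-yl]triphenylphosphonium bromide; 23 (2E,4E,6E,8E,10E)-11-[(2R,6S,7aR)-6-hydroxy-4,4,7a-trimethyl-2,4,5,6,7,7a-hexahydro-1-benzofuran-2-yl]-2,7-dimethyldodeca-2,4,6,8,10-pentaenal
Product: 25 (3S,5R,6R,3'S,5'R,8'R)-5',8'-epoxy-5,6,5',8'-tetrahydro-β,β-carotene-3,5,6,3'-tetrol, via phosphonium ylide 24 (not isolated)
Conditions: NaOMe, MeOH–CH2Cl2, 0 °C to rt; then heptane–EtOH, 70 °C
Reagents that add atoms: none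
Why: Second Wittig olefination: ylide 24 should condense with the C25 aldehyde to form C11=C12 and complete the C40 polyene under basic conditions that spare the tertiary allylic 6-OH and the allylic ether at C8', and heating equilibrates the new double bond to (E).

Compound list
1 | mesityl oxide (4-methylpent-3-en-2-one) | CC(=O)C=C(C)C | starting material
2 | lithium 4-methylpenta-1,3-dien-2-olate | [Li+].[O-]C(=C)C=C(C)C | intermediate
3 | tert-butyldimethyl[(4-methylpenta-1,3-dien-2-yl)oxy]silane | C=C(O[Si](C)(C)C(C)(C)C)C=C(C)C | intermediate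
4 | methyl but-2-ynoate | CC#CC(=O)OC | starting material
5 | methyl 4-[(tert-butyldimethylsilyl)oxy]-2,6,6-trimethylcyclohexa-1,4-diene-1-carboxylate | COC(=O)C1=C(C)CC(O[Si](C)(C)C(C)(C)C)=CC1(C)C | intermediate
6 | {4-[(tert-butyldimethylsilyl)oxy]-2,6,6-trimethylcyclohexa-1,4-dien-1-yl}methanol | OCC1=C(C)CC(O[Si](C)(C)C(C)(C)C)=CC1(C)C | intermediate
7 | [(1S,6S)-4-[(tert-butyldimethylsilyl)oxy]-2,2,6-trimethyl-7-oxabicyclo[4.1.0]hept-3-en-1-yl]methanol | OC[C@]12O[C@@]1(C)CC(O[Si](C)(C)C(C)(C)C)=CC2(C)C | intermediate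
8 | (1S,6S)-1-(hydroxymethyl)-2,2,6-trimethyl-7-oxabicyclo[4.1.0]heptan-4-one | OC[C@]12O[C@@]1(C)CC(=O)CC2(C)C | intermediate
9 | (3R,4S)-3,4-dihydroxy-4-(hydroxymethyl)-3,5,5-trimethylcyclohexan-1-one | OC[C@@]1(O)C(C)(C)CC(=O)C[C@@]1(C)O | intermediate
10 | (1R,2R)-1,2-dihydroxy-2,6,6-trimethyl-4-oxocyclohexane-1-carbaldehyde | O=C[C@@]1(O)C(C)(C)CC(=O)C[C@@]1(C)O | intermediate
11 | ethyl (2E)-4-(diethoxyphosphoryl)-3-methylbut-2-enoate | CCOC(=O)/C=C(\C)CP(=O)(OCC)OCC | starting material
12 | lithium salt of the α-phosphoryl carbanion of 11 | [Li+].CCOC(=O)/C=C(\C)[CH-]P(=O)(OCC)OCC | intermediate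
13 | ethyl (2E,4E)-5-[(1R,2R)-1,2-dihydroxy-2,6,6-trimethyl-4-oxocyclohexyl]-3-methylpenta-2,4-dienoate | CCOC(=O)/C=C(\C)/C=C/[C@@]1(O)C(C)(C)CC(=O)C[C@@]1(C)O | intermediate
14 | ethyl (2E,4E)-3-methyl-5-[(1R,2R,4S)-1,2,4-trihydroxy-2,6,6-trimethylcyclohexyl]penta-2,4-dienoate | CCOC(=O)/C=C(\C)/C=C/[C@@]1(O)C(C)(C)C[C@H](O)C[C@@]1(C)O | intermediate
15 | (1R,2R,4S)-1-[(1E,3E)-5-hydroxy-3-methylpenta-1,3-dien-1-yl]-2,6,6-trimethylcyclohexane-1,2,4-triol | OC/C=C(\C)/C=C/[C@@]1(O)C(C)(C)C[C@H](O)C[C@@]1(C)O | intermediate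
16 | (1R,2R,4S)-1-[(1E,3E)-5-bromo-3-methylpenta-1,3-dien-1-yl]-2,6,6-trimethylcyclohexane-1,2,4-triol | BrC/C=C(\C)/C=C/[C@@]1(O)C(C)(C)C[C@H](O)C[C@@]1(C)O | intermediate
17 | [(2E,4E)-3-methyl-5-[(1R,2R,4S)-1,2,4-trihydroxy-2,6,6-trimethylcyclohexyl]penta-2,4-dien-1-yl]triphenylphosphonium bromide | c2ccccc2[P+](c3ccccc3)(c4ccccc4)C/C=C(\C)/C=C/[C@@]1(O)C(C)(C)C[C@H](O)C[C@@]1(C)O.[Br-] | intermediate
18 | (2R,6S,7aR)-2-[(2E)-4-hydroxybut-2-en-2-yl]-4,4,7a-trimethyl-2,4,5,6,7,7a-hexahydro-1-benzofuran-6-ol | OC/C=C(\C)[C@H]1C=C2C(C)(C)C[C@H](O)C[C@@]2(C)O1 | intermediate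
19 | (2R,6S,7aR)-2-[(2E)-4-bromobut-2-en-2-yl]-4,4,7a-trimethyl-2,4,5,6,7,7a-hexahydro-1-benzofuran-6-ol | BrC/C=C(\C)[C@H]1C=C2C(C)(C)C[C@H](O)C[C@@]2(C)O1 | intermediate
20 | [(2E)-3-[(2R,6S,7aR)-6-hydroxy-4,4,7a-trimethyl-2,4,5,6,7,7a-hexahydro-1-benzofuran-2-yl]but-2-en-1-yl]triphenylphosphonium bromide | c3ccccc3[P+](c4ccccc4)(c5ccccc5)C/C=C(\C)[C@H]1C=C2C(C)(C)C[C@H](O)C[C@@]2(C)O1.[Br-] | intermediate
21 | (2E,4E,6E)-2,7-dimethylocta-2,4,6-trienedial | O=C/C(C)=C/C=C/C=C(C)/C=O | starting material
22 | triphenylphosphonium ylide of 20 (carbanion at C11') | c3ccccc3[P+](c4ccccc4)(c5ccccc5)[CH-]/C=C(\C)[C@H]1C=C2C(C)(C)C[C@H](O)C[C@@]2(C)O1 | intermediate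
23 | (2E,4E,6E,8E,10E)-11-[(2R,6S,7aR)-6-hydroxy-4,4,7a-trimethyl-2,4,5,6,7,7a-hexahydro-1-benzofuran-2-yl]-2,7-dimethyldodeca-2,4,6,8,10-pentaenal | CC(/C=O)=C\C=C\C=C(C)\C=C\C=C(/C)[C@H]1C=C2C(C)(C)C[C@H](O)C[C@@]2(C)O1 | intermediate
24 | triphenylphosphonium ylide of 17 (carbanion at C11) | c2ccccc2[P+](c3ccccc3)(c4ccccc4)[CH-]/C=C(\C)/C=C/[C@@]1(O)C(C)(C)C[C@H](O)C[C@@]1(C)O | intermediate
25 | (3S,5R,6R,3'S,5'R,8'R)-5',8'-epoxy-5,6,5',8'-tetrahydro-β,β-carotene-3,5,6,3'-tetrol | CC(/C=C/C=C(C)/C=C/[C@@]1(O)C(C)(C)C[C@H](O)C[C@@]1(C)O)=C\C=C\C=C(C)\C=C\C=C(/C)[C@H]1C=C2C(C)(C)C[C@H](O)C[C@@]2(C)O1 | target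

Total step count: 14. Longest linear sequence: 13 steps (steps 1 to 9, then 11, 12, 13 and 14).

Steps most likely to fail

Step 11. The configuration at C8' may be eroded if the new bis-allylic ether re-ionises, or if the cation rotates about C7–C8 before it is captured. Capture of the cation at C6 by the 3-hydroxyl is a competing process. The fallback gives up kinetic control and sets out again from 15. The ring closure is run under equilibrating conditions (TsOH, CH2Cl2, rt), which should give 18 together with its C8' epimer, (2S,6S,7aR)-2-[(2E)-4-hydroxybut-2-en-2-yl]-4,4,7a-trimethyl-2,4,5,6,7,7a-hexahydro-1-benzofuran-6-ol F1. The two diastereomers are separated by chromatography and F1 is returned to the same acid treatment, so that the material is funnelled by recycling into 18, where the route is rejoined.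

Step 2. The cycloaddition may be too slow at the fully substituted diene terminus, so that polymerisation of the diene or its isomerisation by a 1,5-hydrogen shift takes over. The fallback sets out from 1 and builds the same two ring bonds stepwise by a Robinson-type Michael–aldol annulation with ethyl acetoacetate (BF3·OEt2), which should give racemic ethyl 2,6,6-trimethyl-4-oxocyclohex-2-ene-1-carboxylate F2. Ketalisation with ethylene glycol (TsOH, toluene, removal of water) moves the alkene out of conjugation with the ketone and should give ethyl 7,9,9-trimethyl-1,4-dioxaspiro[4.5]dec-7-ene-8-carboxylate F3. Reduction with i-Bu2AlH gives (7,9,9-trimethyl-1,4-dioxaspiro[4.5]dec-7-en-8-yl)methanol F4. Sharpless epoxidation with L-(+)-diethyl tartrate gives [(1'S,6'S)-2',2',6'-trimethylspiro[1,3-dioxolane-2,4'-[7]oxabicyclo[4.1.0]heptan]-1'-yl]methanol F5. Aqueous HClO4 then opens the epoxide at C5 and removes the ketal, and the route is rejoined at 9.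

Step 5. Opening through a free C5 cation would lose the inversion at C5, and eliminative opening of the β,γ-epoxy ketone, or dehydration of the β-hydroxy ketone, would destroy C5 altogether. The fallback sets out from 7 and opens the epoxide before the ketone is unmasked. Ti(O-i-Pr)4-mediated opening with benzoic acid (CH2Cl2, rt) should deliver the carboxylate to C5 with inversion and give (1R,2S)-5-[(tert-butyldimethylsilyl)oxy]-2-hydroxy-2-(hydroxymethyl)-1,3,3-trimethylcyclohex-4-en-1-yl benzoate F6. i-Bu2AlH removes the benzoate and gives (1S,2R)-4-[(tert-butyldimethylsilyl)oxy]-1-(hydroxymethyl)-2,6,6-trimethylcyclohex-4-ene-1,2-diol F7. Buffered hydrolysis of the silyl enol ether (AcOH–THF–H2O, 0 °C) then returns the route to 9.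

Further compounds
F1 | step 11 | (2S,6S,7aR)-2-[(2E)-4-hydroxybut-2-en-2-yl]-4,4,7a-trimethyl-2,4,5,6,7,7a-hexahydro-1-benzofuran-6-ol | OC/C=C(\C)[C@@H]1C=C2C(C)(C)C[C@H](O)C[C@@]2(C)O1
F2 | step 2 | ethyl 2,6,6-trimethyl-4-oxocyclohex-2-ene-1-carboxylate (racemic) | CCOC(=O)C1C(C)=CC(=O)CC1(C)C
F3 | step 2 | ethyl 7,9,9-trimethyl-1,4-dioxaspiro[4.5]dec-7-ene-8-carboxylate | CCOC(=O)C1=C(C)CC2(CC1(C)C)OCCO2
F4 | step 2 | (7,9,9-trimethyl-1,4-dioxaspiro[4.5]dec-7-en-8-yl)methanol | OCC1=C(C)CC2(CC1(C)C)OCCO2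
F5 | step 2 | [(1'S,6'S)-2',2',6'-trimethylspiro[1,3-dioxolane-2,4'-[7]oxabicyclo[4.1.0]heptan]-1'-yl]methanol | OC[C@]12O[C@@]1(C)CC3(CC2(C)C)OCCO3
F6 | step 5 | (1R,2S)-5-[(tert-butyldimethylsilyl)oxy]-2-hydroxy-2-(hydroxymethyl)-1,3,3-trimethylcyclohex-4-en-1-yl benzoate | OC[C@@]1(O)C(C)(C)C=C(O[Si](C)(C)C(C)(C)C)C[C@@]1(C)OC(=O)c2ccccc2
F7 | step 5 | (1S,2R)-4-[(tert-butyldimethylsilyl)oxy]-1-(hydroxymethyl)-2,6,6-trimethylcyclohex-4-ene-1,2-diol | OC[C@@]1(O)C(C)(C)C=C(O[Si](C)(C)C(C)(C)C)C[C@@]1(C)O
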